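**Assumption:** atoms are labelled C1–C15 in germacranolide fashion (ring C1–C10, lactone C11/C12 on C7 with O on C6, exocyclic methylene C13, CHO = C14, CH2OH = C15); Grignard solutions are bought as such.

**Retrosynthetic overview**
1. Target ⇐ desilylation (O-15) and a late SeO2 allylic oxidation of a C10 methyl group; its [2,3] step both installs C14 and turns C1=C10 from ring-trans to ring-cis.
2. Both rings are cut together: C6–C7 (chromium-mediated intramolecular allylation of a (Z)-type enal) and C12–O6 (lactonisation of the resulting alkoxide) lead back to an open-chain chloro ester aldehyde.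
3. That seco compound ⇐ cross-metathesis at C1=C10 of a west enal (C1–C6, C15) with an east allylic chloride (C7–C14).
4. West ⇐ anti-carbomagnesiation of but-2-yne-1,4-diol. East ⇐ CBS reduction (C9), Felkin-controlled vinylation (C8), cross-metathesis with methyl 2-(chloromethyl)acrylate.
5. Ring order: no ring before step 12; there the ten-membered carbocycle and the α-methylene-γ-lactone form in one operation.

**Route**

Step 1
Reactants: 1 but-2-yne-1,4-diol; 2 but-3-en-1-ylmagnesium bromide
Product: 4 (2E)-2-(but-3-en-1-yl)but-2-ene-1,4-diol, via magnesium chelate 3 (not isolated)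
Conditions: 2 (3.3 equiv), CuI (10 mol %), THF, 0 °C → reflux; aq. NH4Cl
Reagents that add atoms: none
Why: Copper-catalysed hydroxyl-directed anti-carbomagnesiation of a propargylic alcohol (Duboudin–Jousseaume reaction): the butenyl group adds next to one alkoxide while magnesium is held on the other alkyne carbon in chelate 3, so protonation leaves the two CH2OH groups trans and C6 cis to the chain, the ring-cis C4=C5 geometry of the target.

Step 2
Reactants: 4 (2E)-2-(but-3-en-1-yl)but-2-ene-1,4-diol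
Product: 5 (2E)-3-(hydroxymethyl)hepta-2,6-dienal
Conditions: TEMPO (2,2,6,6-tetramethylpiperidin-1-oxyl, 10 mol %), PhI(OAc)2 (1.05 equiv), CH2Cl2, 0 °C
Reagents that add atoms: none
Why: Oxoammonium (TEMPO) oxidation is sensitive to crowding and should take the CH2OH on the CH= carbon (future C6) ahead of the one on the fully substituted carbon; CHO and the remaining CH2OH are trans, so no lactol forms.

Step 3
Reactants: 5 (2E)-3-(hydroxymethyl)hepta-2,6-dienal
Product: 6 (2E)-3-({[tert-butyl(dimethyl)silyl]oxy}methyl)hepta-2,6-dienal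
Conditions: TBSCl, imidazole, CH2Cl2, 0 °C → rt
Reagents that add atoms: tert-butyldimethylsilyl chloride, C[Si](C)(Cl)C(C)(C)C
Why: Silyl ether formation masks O-15 until the last step.

Step 4
Reactants: 7 ethyl 2,2-diethoxyacetate; 8 prop-1-en-2-ylmagnesium bromide
Product: 9 1,1-diethoxy-3-methylbut-3-en-2-one
Conditions: 8 (1.1 equiv), THF, −78 °C; aq. NH4Cl
Reagents that add atoms: none
Why: Acyl substitution of an α,α-dialkoxy ester by one equivalent of Grignard reagent at −78 °C is a standard ketone synthesis that does not over-add.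

Step 5
Reactants: 9 1,1-diethoxy-3-methylbut-3-en-2-one
Product: 10 (2S)-1,1-diethoxy-3-methylbut-3-en-2-ol
Conditions: (S)-1-methyl-3,3-diphenyltetrahydro-1H,3H-pyrrolo[1,2-c][1,3,2]oxazaborole (10 mol %), BH3·SMe2, THF, −30 °C; MeOH
Reagents that add atoms: none
Why: Corey–Bakshi–Shibata reduction: with the isopropenyl group acting as the large substituent the (S)-catalyst gives the (S)-alcohol (future C9); the enantiomeric catalyst is used if the acetal turns out to be the controlling group.

Step 6
Reactants: 10 (2S)-1,1-diethoxy-3-methylbut-3-en-2-ol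
Product: 11 (2S)-1,1-diethoxy-3-methylbut-3-en-2-yl acetate
Conditions: Ac2O, Et3N, 4-(dimethylamino)pyridine (5 mol %), CH2Cl2, 0 °C
Reagents that add atoms: acetic anhydride, CC(=O)OC(C)=O
Why: Acyl-transfer acetylation installs the C9 acetate of the target early, where it also serves as the polar α-substituent for step 8.

Step 7
Reactants: 11 (2S)-1,1-diethoxy-3-methylbut-3-en-2-yl acetate
Product: 12 (2S)-3-methyl-1-oxobut-3-en-2-yl acetate
Conditions: CF3CO2H/H2O (9:1), CH2Cl2, 0 °C; crude used at once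
Reagents that add atoms: water, O
Why: Acid-catalysed acetal hydrolysis frees the aldehyde without base, so the α-acetoxy stereocentre and the β,γ-double bond are not disturbed.

Step 8
Reactants: 12 (2S)-3-methyl-1-oxobut-3-en-2-yl acetate; 13 bromoethene
Product: 14 (3R,4S)-3-hydroxy-5-methylhexa-1,5-dien-4-yl acetate
Conditions: 13 (3 equiv), CrCl2 (4 equiv), NiCl2 (2 mol %), DMF, 0 → 25 °C; aq. work-up
Reagents that add atoms: none
Why: Nozaki–Hiyama–Kishi vinylation under neutral conditions (no acetyl migration): polar Felkin–Anh addition anti to the acetoxy group sets C8 as the 8,9-anti isomer.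

Step 9
Reactants: 14 (3R,4S)-3-hydroxy-5-methylhexa-1,5-dien-4-yl acetate; 15 methyl 2-(chloromethyl)prop-2-enoate
Product: 16 methyl (2Z,4R,5S)-5-acetoxy-2-(chloromethyl)-4-hydroxy-6-methylhepta-2,6-dienoate
Conditions: 15 (4 equiv), RuCl2(H2IMes)(=CH–C6H4-2-OiPr) (second-generation Hoveyda–Grubbs catalyst, H2IMes = 1,3-dimesitylimidazolidin-2-ylidene, 7 mol %), CH2Cl2, 40 °C
Reagents that add atoms: none
Why: Olefin cross-metathesis of the monosubstituted vinyl group with excess 2-substituted acrylate (the isopropenyl group does not couple with this partner) gives the thermodynamically preferred trisubstituted enoate with C8 trans to the ester.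

Step 10
Reactants: 16 methyl (2Z,4R,5S)-5-acetoxy-2-(chloromethyl)-4-hydroxy-6-methylhepta-2,6-dienoate; 6 (2E)-3-({[tert-butyl(dimethyl)silyl]oxy}methyl)hepta-2,6-dienal
Product: 17 methyl (2Z,4R,5S,6E,10E)-5-acetoxy-10-({[tert-butyl(dimethyl)silyl]oxy}methyl)-2-(chloromethyl)-4-hydroxy-6-methyl-12-oxododeca-2,6,10-trienoate
Conditions: 6 (3 equiv), RuCl2(H2IMes)(=CH–C6H4-2-OiPr) (10 mol %), toluene, 60 °C, N2 sparge
Reagents that add atoms: none
Why: Cross-metathesis of a terminal alkene with a 1,1-disubstituted alkene builds C1=C10, mainly with C9 trans to C2; this geometry need not be controlled because step 13 resets it.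

Step 11
Reactants: 17 methyl (2Z,4R,5S,6E,10E)-5-acetoxy-10-({[tert-butyl(dimethyl)silyl]oxy}methyl)-2-(chloromethyl)-4-hydroxy-6-methyl-12-oxododeca-2,6,10-trienoate
Product: 18 methyl (2Z,4R,5S,6E,10E)-5-acetoxy-10-({[tert-butyl(dimethyl)silyl]oxy}methyl)-2-(chloromethyl)-6-methyl-4-[(2-methylprop-2-enoyl)oxy]-12-oxododeca-2,6,10-trienoate
Conditions: methacryloyl chloride, iPr2NEt, CH2Cl2, −20 → 0 °C
Reagents that add atoms: methacryloyl chloride, C=C(C)C(Cl)=O
Why: Esterification with the acid chloride and a hindered, non-nucleophilic base puts the methacrylate on O-8 without displacing the allylic chloride.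

Step 12
Reactants: 18 methyl (2Z,4R,5S,6E,10E)-5-acetoxy-10-({[tert-butyl(dimethyl)silyl]oxy}methyl)-2-(chloromethyl)-6-methyl-4-[(2-methylprop-2-enoyl)oxy]-12-oxododeca-2,6,10-trienoate
Product: 21 (6R,7S,8R,9S)-9-acetoxy-15-(tert-butyldimethylsilyloxy)-8-(methacryloyloxy)germacra-1(10),4,11(13)-trien-12,6-olide with C9 trans to C2 at C1=C10 and C15 trans to C6 at C4=C5, via allylchromium 19 (not isolated), via chromium alkoxide 20 (not isolated)
Conditions: CrCl2 (8 equiv), LiI (20 mol %), DMF/THF (1:1), 2 mM by syringe pump, 25 → 40 °C; aq. work-up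
Reagents that add atoms: none
Why: Nozaki–Hiyama (chromium Barbier-type) allylation with lactonisation: allylchromium 19 adds through its γ-carbon C7 to the C6 aldehyde on the C7 face syn to the C9 tether with H-8 eclipsing the alkene (gives 7S), the (Z)-type enal favouring the trans 6R,7S fusion as in related germacranolide closures, and alkoxide 20 then lactonises onto the methyl ester, so carbocycle and lactone form in one operation.

Step 13
Reactants: 21 (6R,7S,8R,9S)-9-acetoxy-15-(tert-butyldimethylsilyloxy)-8-(methacryloyloxy)germacra-1(10),4,11(13)-trien-12,6-olide (C9 trans to C2)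
Product: 23 (6R,7S,8R,9S)-9-acetoxy-15-(tert-butyldimethylsilyloxy)-8-(methacryloyloxy)-14-oxogermacra-1(10),4,11(13)-trien-12,6-olide with C9 cis to C2 at C1=C10, via allylic alcohol 22 (not isolated)
Conditions: SeO2 (0.5 equiv), t-BuOOH (3 equiv), CH2Cl2, 25 °C; aq. work-up; then Dess–Martin periodinane, CH2Cl2, 0 °C
Reagents that add atoms: selenium dioxide, O=[Se]=O; tert-butyl hydroperoxide, CC(C)(C)OO (terminal source of the C14 oxygen)
Why: Riley allylic oxidation: the ene reaction at the only alkene without two allylic oxygens takes H from the C10 methyl group, and the [2,3]-sigmatropic shift returns the double bond with the new CH2OH trans to C2 (C9 now cis to C2, the target geometry) to give 22, which Dess–Martin oxidation turns into the enal.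

Step 14
Reactants: 23 (6R,7S,8R,9S)-9-acetoxy-15-(tert-butyldimethylsilyloxy)-8-(methacryloyloxy)-14-oxogermacra-1(10),4,11(13)-trien-12,6-olide
Product: 24 CNP0147326.13, (6R,7S,8R,9S)-9-acetoxy-15-hydroxy-8-(methacryloyloxy)-14-oxogermacra-1(10),4,11(13)-trien-12,6-olide (both ring alkenes ring-cis)
Conditions: HF·pyridine, THF/pyridine, 0 °C
Reagents that add atoms: none
Why: Fluoride desilylation under buffered conditions leaves the enal, both esters and the α-methylene lactone untouched.

**Compound list**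
1 | but-2-yne-1,4-diol | OCC#CCO | starting material
2 | but-3-en-1-ylmagnesium bromide | C=CCC[Mg]Br | starting material
3 | five-membered alkenylmagnesium alkoxide chelate (Mg on C5 and O-15, O-6 as OMgBr) | C=CCCC1=C(CO[Mg]Br)[Mg]OC1 | intermediate
4 | (2E)-2-(but-3-en-1-yl)but-2-ene-1,4-diol | OC/C=C(/CO)CCC=C | intermediate
5 | (2E)-3-(hydroxymethyl)hepta-2,6-dienal (CHO cis to the butenyl chain) | O=C/C=C(/CO)CCC=C | intermediate
6 | (2E)-3-({[tert-butyl(dimethyl)silyl]oxy}methyl)hepta-2,6-dienal | O=C/C=C(/CO[Si](C)(C)C(C)(C)C)CCC=C | intermediate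
7 | ethyl 2,2-diethoxyacetate | CCOC(OCC)C(=O)OCC | starting material
8 | prop-1-en-2-ylmagnesium bromide | CC(=C)[Mg]Br | starting material
9 | 1,1-diethoxy-3-methylbut-3-en-2-one | CCOC(OCC)C(=O)C(C)=C | intermediate
10 | (2S)-1,1-diethoxy-3-methylbut-3-en-2-ol | C=C(C)[C@H](O)C(OCC)OCC | intermediate
11 | (2S)-1,1-diethoxy-3-methylbut-3-en-2-yl acetate | C=C(C)[C@H](OC(C)=O)C(OCC)OCC | intermediate
12 | (2S)-3-methyl-1-oxobut-3-en-2-yl acetate | C=C(C)[C@H](OC(C)=O)C=O | intermediate
13 | bromoethene | C=CBr | starting material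
14 | (3R,4S)-3-hydroxy-5-methylhexa-1,5-dien-4-yl acetate | C=C[C@@H](O)[C@@H](OC(C)=O)C(C)=C | intermediate
15 | methyl 2-(chloromethyl)prop-2-enoate | C=C(CCl)C(=O)OC | starting material
16 | methyl (2Z,4R,5S)-5-acetoxy-2-(chloromethyl)-4-hydroxy-6-methylhepta-2,6-dienoate | COC(=O)/C(CCl)=C/[C@@H](O)[C@@H](OC(C)=O)C(C)=C | intermediate
17 | methyl (2Z,4R,5S,6E,10E)-5-acetoxy-10-({[tert-butyl(dimethyl)silyl]oxy}methyl)-2-(chloromethyl)-4-hydroxy-6-methyl-12-oxododeca-2,6,10-trienoate | COC(=O)/C(CCl)=C/[C@@H](O)[C@@H](OC(C)=O)/C(C)=C/CC/C(CO[Si](C)(C)C(C)(C)C)=C\C=O | intermediate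
18 | 4-O-methacrylate of 17 | COC(=O)/C(CCl)=C/[C@@H](OC(=O)C(C)=C)[C@@H](OC(C)=O)/C(C)=C/CC/C(CO[Si](C)(C)C(C)(C)C)=C\C=O | intermediate
19 | allylchromium dichloride derived from 18 (CrCl2 in place of Cl on C13) | COC(=O)/C(C[Cr](Cl)Cl)=C/[C@@H](OC(=O)C(C)=C)[C@@H](OC(C)=O)/C(C)=C/CC/C(CO[Si](C)(C)C(C)(C)C)=C\C=O | intermediate
20 | ring-closed ten-membered chromium alkoxide (C6–OCrCl2, C7 bearing the methyl acrylate unit) | C=C(C)C(=O)O[C@@H]1[C@@H](C(=C)C(=O)OC)[C@H](O[Cr](Cl)Cl)/C=C(/CO[Si](C)(C)C(C)(C)C)CC/C=C(\C)[C@@H]1OC(C)=O | intermediate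
21 | (6R,7S,8R,9S)-9-acetoxy-15-(tert-butyldimethylsilyloxy)-8-(methacryloyloxy)germacra-1(10),4,11(13)-trien-12,6-olide, C9 trans to C2 | C=C(C)C(=O)O[C@@H]1[C@H]2C(=C)C(=O)O[C@@H]2/C=C(/CO[Si](C)(C)C(C)(C)C)CC/C=C(\C)[C@@H]1OC(C)=O | intermediate
22 | 14-hydroxy derivative with C9 cis to C2 (C14 trans to C2) | C=C(C)C(=O)O[C@@H]1[C@H]2C(=C)C(=O)O[C@@H]2/C=C(/CO[Si](C)(C)C(C)(C)C)CC/C=C(/CO)[C@@H]1OC(C)=O | intermediate
23 | 14-oxo 15-O-TBS ether of the target | C=C(C)C(=O)O[C@@H]1[C@H]2C(=C)C(=O)O[C@@H]2/C=C(/CO[Si](C)(C)C(C)(C)C)CC/C=C(/C=O)[C@@H]1OC(C)=O | intermediate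
24 | CNP0147326.13 | C=C(C)C(=O)O[C@@H]1[C@H]2C(=C)C(=O)O[C@@H]2/C=C(/CO)CC/C=C(/C=O)[C@@H]1OC(C)=O | target

**Totals:** 14 steps; longest linear sequence 11 steps (steps 4–14, from 7).

**Steps most likely to fail**

Step 12 (ring closure, facial selectivity at C6/C7 rests on analogy). The fallback sets out from 16 and 6 and comes back at 23. The C6–C7 bond is made between the fragments instead: CrCl2/LiI-mediated intermolecular allylation of enal 6 with chloride 16, with lactonisation of the C6 alkoxide, gives the acyclic trans-lactone F4 (diastereomers separated here). Ring-closing metathesis with the same ruthenium catalyst at 2 mM then closes C1=C10, the ten-membered ring forcing C9 cis to C2, to give hydroxy lactone F5. Methacryloylation gives ester F6, the C1=C10 geometric isomer of 21, which is taken through step 13 to 23.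

Step 10 (cross-metathesis onto a hindered isopropenyl carbinol acetate). The fallback sets out from 16 and 5 and comes back at 17. The metathesis is made intramolecular with a temporary silicon tether: 16, then 5, are joined through their free hydroxyl groups with iPr2SiCl2/imidazole to the mixed silaketal F1. Ring-closing metathesis forms C1=C10 inside the eleven-membered cyclic silaketal F2. HF·pyridine releases the diol F3, whose primary allylic hydroxyl is silylated selectively (TBSCl, imidazole, −20 °C) to give 17.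

Step 13 (late SeO2 oxidation of an alkene deactivated by the C9 acetate). The fallback sets out from 21 and comes back at 23. Photo-oxygenation (O2, tetraphenylporphyrin, visible light) of C1=C10 gives the secondary allylic hydroperoxide F7 (OOH on C1, exocyclic C10=C14). Allylic (Schenck) rearrangement moves it to the primary hydroperoxide F8 with the C1=C10 bond restored. Ac2O/pyridine (Kornblum–DeLaMare dehydration) then gives aldehyde 23.

Further compounds
F1 | step 10 | diisopropylsilylene ketal joining O-8 of 16 and O-15 of 5 | COC(=O)/C(CCl)=C/[C@@H](O[Si](C(C)C)(C(C)C)OC/C(CCC=C)=C/C=O)[C@@H](OC(C)=O)C(C)=C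
F2 | step 10 | eleven-membered cyclic silaketal with C1=C10 closed (C9 trans to C2) | COC(=O)/C(CCl)=C/[C@H]1O[Si](C(C)C)(C(C)C)OC/C(=C/C=O)CC/C=C(C)/[C@@H]1OC(C)=O
F3 | step 10 | 8,15-diol (17 without the silyl group) | COC(=O)/C(CCl)=C/[C@@H](O)[C@@H](OC(C)=O)/C(C)=C/CC/C(CO)=C\C=O
F4 | step 12 | acyclic trans-α-methylene lactone (C6–C7 joined, free 8-OH, terminal C1 vinyl, C10 isopropenyl) | C=C(C)[C@H](OC(C)=O)[C@H](O)[C@H]1C(=C)C(=O)O[C@@H]1/C=C(/CO[Si](C)(C)C(C)(C)C)CCC=C
F5 | step 12 | ten-membered 8-hydroxy lactone, C9 cis to C2 | O[C@@H]1[C@H]2C(=C)C(=O)O[C@@H]2/C=C(/CO[Si](C)(C)C(C)(C)C)CC/C=C(/C)[C@@H]1OC(C)=O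
F6 | step 12 | 8-O-methacrylate of F5 (C1=C10 geometric isomer of 21) | C=C(C)C(=O)O[C@@H]1[C@H]2C(=C)C(=O)O[C@@H]2/C=C(/CO[Si](C)(C)C(C)(C)C)CC/C=C(/C)[C@@H]1OC(C)=O
F7 | step 13 | C1-hydroperoxide with exocyclic C10=C14 (C1 epimers) | C=C(C)C(=O)O[C@@H]1[C@H]2C(=C)C(=O)O[C@@H]2/C=C(/CO[Si](C)(C)C(C)(C)C)CCC(OO)C(=C)[C@@H]1OC(C)=O
F8 | step 13 | C14-hydroperoxide with C1=C10 restored (C14 trans to C2) | C=C(C)C(=O)O[C@@H]1[C@H]2C(=C)C(=O)O[C@@H]2/C=C(/CO[Si](C)(C)C(C)(C)C)CC/C=C(/COO)[C@@H]1OC(C)=O
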